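**Retrosynthetic overview** (ring A = the propyl-bearing dioxine; ring B = the methoxy-ketal dioxine carrying CH2CO2Me)
1. Ring A is a cis-3,6-dialkyl-3,6-dihydro-1,2-dioxine: C3–H and C6–H are cis across the O1–O2 bridge with C4=C5 between them. This is the retron of singlet oxygen plus an (E,E)-1,3-diene, so ring A is disconnected last by a [4+2] photooxygenation of a (4E,6E)-deca-4,6-dienyl chain on intact ring B. The ring B olefin, flanked by the ketal carbon and the peroxy-bearing carbon, is inert to singlet oxygen.
2. The dienyl chain comes from Julia–Kocienski olefination of an enal with a butyl tetrazolyl sulfone; the enal comes from cross-metathesis of a pent-4-enyl ring B with crotonaldehyde.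
3. Ring B (first ring) comes from 6-exo hemiketalisation of a (Z)-γ-hydroperoxy enone, generated by E→Z photoisomerisation, followed by methyl peroxyketal formation.
4. The (E)-γ-peroxy enone comes from a Wittig reaction of an α-peroxy aldehyde with a keto ylide. The C–OO stereocentre comes from SN2 displacement (inversion) by a protected hydroperoxide on the triflate of dimethyl (S)-malate.
5. Ring order: ring B (step 8), then ring A (step 13).

Key step: step 13

Remark: the (CH2)3 spacer insulates the ring A diene from the ring B stereocentres. Ring B is therefore fixed from the chiral pool, and the single stereoisomer of ring A is reached by separating the two cis cycloadducts, which are diastereomers; the route does not control which diene face is attacked.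

Step 1
Reactants: 1 2,3-dimethylbut-2-ene
Product: 2 2-methoxypropan-2-yl hydroperoxide
Conditions: O3, MeOH/CH2Cl2, −78 °C; N2 purge, warm to 0 °C
Reagents that add atoms: ozone [O-][O+]=O; methanol CO
Why: Ozonolysis (Criegee mechanism) with trapping of the acetone carbonyl oxide by methanol should give the α-methoxy hydroperoxide, a mono-protected hydrogen peroxide.

Step 2
Reactants: 3 dimethyl (2S)-2-hydroxybutanedioate (dimethyl (S)-malate)
Product: 4 dimethyl (2S)-2-{[(trifluoromethyl)sulfonyl]oxy}butanedioate
Conditions: Tf2O, 2,6-lutidine, CH2Cl2, −78 to −40 °C; used directly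
Reagents that add atoms: trifluoromethanesulfonic anhydride O=S(=O)(OS(=O)(=O)C(F)(F)F)C(F)(F)F
Why: O-sulfonylation with retention converts the chiral-pool carbinol into an α-triflyloxy ester, a strong SN2 electrophile.

Step 3
Reactants: 4 dimethyl (2S)-2-{[(trifluoromethyl)sulfonyl]oxy}butanedioate; 2 2-methoxypropan-2-yl hydroperoxide
Product: 6 dimethyl (2R)-2-[(2-methoxypropan-2-yl)peroxy]butanedioate, via potassium peroxide salt 5 (not isolated)
Conditions: KOtBu (1.0 equiv), 18-crown-6 (cat.), THF, −78 °C; then 4, −78 to −20 °C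
Reagents that add atoms: none
Why: O-alkylation of a hydroperoxide by a secondary sulfonate: SN2 attack of the α-effect peroxide anion on the α-triflyloxy ester with inversion sets the R configuration of the C–OO centre (future C3 of ring B), and low temperature with one equivalent of base should hold back E2 elimination to dimethyl fumarate.

Step 4
Reactants: 6 dimethyl (2R)-2-[(2-methoxypropan-2-yl)peroxy]butanedioate
Product: 7 methyl (3R)-3-[(2-methoxypropan-2-yl)peroxy]-4-oxobutanoate
Conditions: iBu2AlH (1.1 equiv), CH2Cl2, −78 °C; aq. potassium sodium tartrate; used crude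
Reagents that add atoms: none
Why: Partial ester reduction: the ester next to the peroxy-bearing carbon is inductively activated and can chelate aluminium through the peroxy oxygen, so it should be reduced selectively to the aluminium hemiacetal and released as the aldehyde, leaving the remote ester and the O–O bond intact.

Step 5
Reactants: 8 methyltriphenylphosphonium bromide; 9 hex-5-enoyl chloride
Product: 12 1-(triphenyl-λ5-phosphanylidene)hept-6-en-2-one, via methylidenetriphenylphosphorane 10 (not isolated), via acylphosphonium chloride 11 (not isolated)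
Conditions: n-BuLi (2 equiv), THF, 0 °C; then 9 (1 equiv), −78 °C to rt
Reagents that add atoms: none
Why: C-acylation of the methylidene ylide followed by transylidation by the second equivalent of ylide should give the stabilised keto ylide.

Step 6
Reactants: 7 methyl (3R)-3-[(2-methoxypropan-2-yl)peroxy]-4-oxobutanoate; 12 1-(triphenyl-λ5-phosphanylidene)hept-6-en-2-one
Product: 13 methyl (3R,4E)-3-[(2-methoxypropan-2-yl)peroxy]-6-oxoundeca-4,10-dienoate
Conditions: CH2Cl2, 0 °C to rt
Reagents that add atoms: none
Why: Wittig olefination with a stabilised keto ylide is base-free and E-selective, so the α-peroxy aldehyde should be converted to the E-enone without epimerisation or fragmentation.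

Step 7
Reactants: 13 methyl (3R,4E)-3-[(2-methoxypropan-2-yl)peroxy]-6-oxoundeca-4,10-dienoate
Product: 14 methyl (3R,4E)-3-hydroperoxy-6-oxoundeca-4,10-dienoate
Conditions: AcOH/THF/H2O (4:2:1), rt
Reagents that add atoms: none
Why: Mild acid hydrolysis of the mixed peroxyketal should free the secondary hydroperoxide without touching the stereocentre.

Step 8
Reactants: 14 methyl (3R,4E)-3-hydroperoxy-6-oxoundeca-4,10-dienoate
Product: 17 methyl 2-[(3R,6S)-6-methoxy-6-(pent-4-en-1-yl)-3,6-dihydro-1,2-dioxin-3-yl]acetate, via (Z)-hydroperoxy enone 15 (not isolated), via dioxinol 16 (not isolated)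
Conditions: hν (350 nm, Pyrex), CH2Cl2, 0 °C; then MeOH, PPTS (cat.), rt; chromatographic separation of the C6 epimers, the unwanted one resubmitted to MeOH/PPTS
Reagents that add atoms: methanol CO
Why: Enone E/Z photoisomerisation with irreversible trapping: the Z isomer is drained by 6-exo-trig addition of the hydroperoxide to the ketone (ring B closes here), and acid-catalysed peroxyketalisation with methanol then sets the ketal centre under equilibrating conditions, so both C6 epimers are expected, the 6S epimer (methoxy trans to CH2CO2Me) is isolated and the other is recycled.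

Step 9
Reactants: 17 methyl 2-[(3R,6S)-6-methoxy-6-(pent-4-en-1-yl)-3,6-dihydro-1,2-dioxin-3-yl]acetate; 18 (2E)-but-2-enal
Product: 19 methyl 2-[(3R,6S)-6-methoxy-6-[(4E)-6-oxohex-4-en-1-yl]-3,6-dihydro-1,2-dioxin-3-yl]acetate
Conditions: second-generation Hoveyda–Grubbs catalyst RuCl2(H2IMes)(=CH-C6H4-2-OiPr) (5 mol %), 18 (5 equiv), CH2Cl2, 40 °C
Reagents that add atoms: none
Why: Olefin cross-metathesis of a terminal alkene with an enal partner is neutral and E-selective, and the hindered, oxygen-flanked ring B olefin should not take part.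

Step 10
Reactants: 20 1-phenyl-1H-tetrazole-5-thiol; 21 1-bromobutane
Product: 22 5-(butylsulfanyl)-1-phenyl-1H-tetrazole
Conditions: K2CO3, acetone, rt
Reagents that add atoms: none
Why: S-alkylation (SN2) of the thiolate with a primary bromide.

Step 11
Reactants: 22 5-(butylsulfanyl)-1-phenyl-1H-tetrazole
Product: 23 5-(butane-1-sulfonyl)-1-phenyl-1H-tetrazole
Conditions: 30% aq. H2O2, (NH4)6Mo7O24·4H2O (cat.), EtOH, 0 °C to rt
Reagents that add atoms: hydrogen peroxide OO
Why: Molybdate-catalysed sulfide-to-sulfone oxidation.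

Step 12
Reactants: 19 methyl 2-[(3R,6S)-6-methoxy-6-[(4E)-6-oxohex-4-en-1-yl]-3,6-dihydro-1,2-dioxin-3-yl]acetate; 23 5-(butane-1-sulfonyl)-1-phenyl-1H-tetrazole
Product: 25 methyl 2-[(3R,6S)-6-[(4E,6E)-deca-4,6-dien-1-yl]-6-methoxy-3,6-dihydro-1,2-dioxin-3-yl]acetate, via potassium sulfonyl carbanion 24 (not isolated)
Conditions: KN(SiMe3)2, DME, −60 °C, 15 min; then 19, −60 °C to rt; aq. NH4Cl
Reagents that add atoms: none
Why: Julia–Kocienski olefination: 1,2-addition of the pre-formed sulfonyl carbanion to the enal, Smiles rearrangement and loss of SO2 and tetrazolate should form the new C6=C7 bond with E geometry (alkyl tetrazolyl sulfone plus enal with a potassium counter-ion in DME is the E-selective pairing), and pre-metalation at low temperature keeps free amide base away from ring B.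

Step 13
Reactants: 25 methyl 2-[(3R,6S)-6-[(4E,6E)-deca-4,6-dien-1-yl]-6-methoxy-3,6-dihydro-1,2-dioxin-3-yl]acetate
Product: 26 methyl 2-[(3R,6S)-6-methoxy-6-{3-[(3R,6S)-6-propyl-3,6-dihydro-1,2-dioxin-3-yl]propyl}-3,6-dihydro-1,2-dioxin-3-yl]acetate
Conditions: O2, 5,10,15,20-tetraphenylporphyrin (1 mol %), visible light (LED), CH2Cl2, −20 °C; preparative HPLC
Reagents that add atoms: dioxygen O=O
Why: Photosensitised singlet oxygen adds across C4 and C7 of the s-cis (4E,6E)-diene in a concerted suprafacial [4+2] cycloaddition, forming both C–O bonds of ring A, placing its O–O bridge and leaving the C4=C5 cis-olefin in one operation; the closest known reaction type is the dye-sensitised photooxygenation of (E,E)-1,4-dialkylbuta-1,3-dienes to cis-3,6-dialkyl-3,6-dihydro-1,2-dioxines. Ring A is closed by intermolecular hetero-Diels–Alder annulation of O2 onto the chain, not by cyclisation of a tethered nucleophile. The relative configuration of the two new stereocentres (cis) is fixed by the E,E geometry of the diene and the delivery of both oxygens to one π-face. The absolute sense at ring A depends on which face is attacked, and the ring B stereocentres five bonds away are not expected to bias it, so 26 should form together with the other cis adduct (epimeric at both ring A centres) and is separated from it by HPLC. The chemoselectivity the step needs, diene over the ring B olefin and over ene pathways, is secured by the unhindered E,E-diene (easy s-cis conformer, no Z substituent) and by the ring B double bond being a cis-1,2-disubstituted olefin deactivated by two allylic C–O bonds.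

**Compound list**
1 | 2,3-dimethylbut-2-ene | CC(C)=C(C)C | starting material
2 | 2-methoxypropan-2-yl hydroperoxide | COC(C)(C)OO | intermediate
3 | dimethyl (2S)-2-hydroxybutanedioate | COC(=O)[C@H](CC(=O)OC)O | starting material
4 | dimethyl (2S)-2-{[(trifluoromethyl)sulfonyl]oxy}butanedioate | COC(=O)[C@H](CC(=O)OC)OS(=O)(=O)C(F)(F)F | intermediate
5 | potassium 2-methoxypropan-2-yl peroxide | COC(C)(C)O[O-].[K+] | intermediate (not isolated)
6 | dimethyl (2R)-2-[(2-methoxypropan-2-yl)peroxy]butanedioate | COC(=O)[C@@H](CC(=O)OC)OOC(C)(C)OC | intermediate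
7 | methyl (3R)-3-[(2-methoxypropan-2-yl)peroxy]-4-oxobutanoate | O=C[C@@H](CC(=O)OC)OOC(C)(C)OC | intermediate
8 | methyltriphenylphosphonium bromide | C[P+](c1ccccc1)(c1ccccc1)c1ccccc1.[Br-] | starting material
9 | hex-5-enoyl chloride | C=CCCCC(Cl)=O | starting material
10 | methylidenetriphenylphosphorane | C=P(c1ccccc1)(c1ccccc1)c1ccccc1 | intermediate (not isolated)
11 | (2-oxohept-6-en-1-yl)triphenylphosphonium chloride | C=CCCCC(=O)C[P+](c1ccccc1)(c1ccccc1)c1ccccc1.[Cl-] | intermediate (not isolated)
12 | 1-(triphenyl-λ5-phosphanylidene)hept-6-en-2-one | C=CCCCC(=O)C=P(c1ccccc1)(c1ccccc1)c1ccccc1 | intermediate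
13 | methyl (3R,4E)-3-[(2-methoxypropan-2-yl)peroxy]-6-oxoundeca-4,10-dienoate | C=CCCCC(=O)/C=C/[C@@H](CC(=O)OC)OOC(C)(C)OC | intermediate
14 | methyl (3R,4E)-3-hydroperoxy-6-oxoundeca-4,10-dienoate | C=CCCCC(=O)/C=C/[C@@H](CC(=O)OC)OO | intermediate
15 | methyl (3R,4Z)-3-hydroperoxy-6-oxoundeca-4,10-dienoate | C=CCCCC(=O)/C=C\[C@@H](CC(=O)OC)OO | intermediate (not isolated)
16 | methyl 2-[(3R)-6-hydroxy-6-(pent-4-en-1-yl)-3,6-dihydro-1,2-dioxin-3-yl]acetate (both C6 anomers) | C=CCCCC1(O)C=C[C@@H](CC(=O)OC)OO1 | intermediate (not isolated)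
17 | methyl 2-[(3R,6S)-6-methoxy-6-(pent-4-en-1-yl)-3,6-dihydro-1,2-dioxin-3-yl]acetate | C=CCCC[C@@]1(OC)C=C[C@@H](CC(=O)OC)OO1 | intermediate
18 | (2E)-but-2-enal | C/C=C/C=O | starting material
19 | methyl 2-[(3R,6S)-6-methoxy-6-[(4E)-6-oxohex-4-en-1-yl]-3,6-dihydro-1,2-dioxin-3-yl]acetate | O=C/C=C/CCC[C@@]1(OC)C=C[C@@H](CC(=O)OC)OO1 | intermediate
20 | 1-phenyl-1H-tetrazole-5-thiol | Sc1nnnn1-c1ccccc1 | starting material
21 | 1-bromobutane | CCCCBr | starting material
22 | 5-(butylsulfanyl)-1-phenyl-1H-tetrazole | CCCCSc1nnnn1-c1ccccc1 | intermediate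
23 | 5-(butane-1-sulfonyl)-1-phenyl-1H-tetrazole | CCCCS(=O)(=O)c1nnnn1-c1ccccc1 | intermediate
24 | potassium 1-[(1-phenyl-1H-tetrazol-5-yl)sulfonyl]butan-1-ide | CCC[CH-]S(=O)(=O)c1nnnn1-c1ccccc1.[K+] | intermediate (not isolated)
25 | methyl 2-[(3R,6S)-6-[(4E,6E)-deca-4,6-dien-1-yl]-6-methoxy-3,6-dihydro-1,2-dioxin-3-yl]acetate | CCC/C=C/C=C/CCC[C@@]1(OC)C=C[C@@H](CC(=O)OC)OO1 | intermediate
26 | methyl 2-[(3R,6S)-6-methoxy-6-{3-[(3R,6S)-6-propyl-3,6-dihydro-1,2-dioxin-3-yl]propyl}-3,6-dihydro-1,2-dioxin-3-yl]acetate | CCC[C@H]1C=C[C@@H](CCC[C@@]2(OC)C=C[C@@H](CC(=O)OC)OO2)OO1 | target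

**Step count:** 13 steps in total; longest linear sequence 9 steps (3 → 4 → 6 → 7 → 13 → 14 → 17 → 19 → 25 → 26).

**Steps most likely to fail**

Step 13. The diene faces are not discriminated, because the nearest stereocentre is five bonds away, so both cis cycloadducts form and they may be hard to separate since they differ only at remote centres. The fallback gives up the cycloaddition and builds ring A by catalyst-controlled 1,4-dioxygenation followed by stereospecific peroxide annulation. Setting out from diene 25, enantioselective platinum-catalysed syn-1,4-diboration (Pt(dba)3, TADDOL-derived phosphonite of the appropriate hand, B2(pin)2, THF) would give methyl 2-[(3R,6S)-6-[(4S,5Z,7R)-4,7-bis(4,4,5,5-tetramethyl-1,3,2-dioxaborolan-2-yl)dec-5-en-1-yl]-6-methoxy-3,6-dihydro-1,2-dioxin-3-yl]acetate F1. Oxidation with retention (Me3NO) would give the syn-enediol methyl 2-[(3R,6S)-6-[(4S,5Z,7R)-4,7-dihydroxydec-5-en-1-yl]-6-methoxy-3,6-dihydro-1,2-dioxin-3-yl]acetate F2. Sulfonylation (Ms2O, pyridine, −20 °C) would give the bis(methanesulfonate) methyl 2-[(3R,6S)-6-[(4S,5Z,7R)-4,7-bis(methanesulfonyloxy)dec-5-en-1-yl]-6-methoxy-3,6-dihydro-1,2-dioxin-3-yl]acetate F3. Double SN2 displacement by hydrogen peroxide (urea–H2O2, Cs2CO3, DMF, −20 °C), inverting both centres, would close ring A as the cis-dioxine and return to the route at target 26. This fallback is longer and less certain than the cycloaddition: the tolerance of ring B to the platinum catalyst and to carbonate would have to be established.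

Step 12. The sulfonyl carbanion or the liberated tetrazolate may fragment ring B, by Kornblum–DeLaMare-type deprotonation at its C3–H or by retro-oxa-Michael expulsion of the peroxide through the ester enolate. The fallback is a base-free ene–diene cross-metathesis. Setting out from olefin 17, the second-generation Hoveyda–Grubbs catalyst and an excess of (3E)-hepta-1,3-diene F4 (from commercial (E)-hex-2-enal and ylide 10) would give diene 25 directly, bypassing 19, 23 and 24. The price would be lower geometric purity at the new C4=C5 bond, which is tolerable because only the E,E isomer should undergo the [4+2] reaction readily.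

Step 3. The basic peroxide anion may cause E2 elimination of the triflate (to dimethyl fumarate), or Kornblum–DeLaMare fragmentation of the α-peroxy ester product. The fallback moves the displacement to a substrate without the acidifying second ester. Setting out from hydroperoxide 2 and commercial (3S)-3-hydroxyoxolan-2-one F5, triflation (Tf2O, 2,6-lutidine) would give (3S)-2-oxooxolan-3-yl trifluoromethanesulfonate F6. SN2 displacement by peroxide salt 5 would give (3R)-3-[(2-methoxypropan-2-yl)peroxy]oxolan-2-one F7. Reduction with iBu2AlH would give the lactol (3R)-3-[(2-methoxypropan-2-yl)peroxy]oxolan-2-ol F8. Wittig reaction with ylide 12 would give (7E,9R)-11-hydroxy-9-[(2-methoxypropan-2-yl)peroxy]undeca-1,7-dien-6-one F9. Oxidation (TEMPO, PhI(OAc)2, aq. MeCN) would give (3R,4E)-3-[(2-methoxypropan-2-yl)peroxy]-6-oxoundeca-4,10-dienoic acid F10, and esterification with Me3SiCHN2 returns to the route at enone 13, bypassing 4, 6 and 7.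

**Further compounds**
F1 | step 13 | methyl 2-[(3R,6S)-6-[(4S,5Z,7R)-4,7-bis(4,4,5,5-tetramethyl-1,3,2-dioxaborolan-2-yl)dec-5-en-1-yl]-6-methoxy-3,6-dihydro-1,2-dioxin-3-yl]acetate | CCC[C@@H](B1OC(C)(C)C(C)(C)O1)/C=C\[C@@H](B1OC(C)(C)C(C)(C)O1)CCC[C@@]1(OC)C=C[C@@H](CC(=O)OC)OO1
F2 | step 13 | methyl 2-[(3R,6S)-6-[(4S,5Z,7R)-4,7-dihydroxydec-5-en-1-yl]-6-methoxy-3,6-dihydro-1,2-dioxin-3-yl]acetate | CCC[C@@H](O)/C=C\[C@@H](O)CCC[C@@]1(OC)C=C[C@@H](CC(=O)OC)OO1
F3 | step 13 | methyl 2-[(3R,6S)-6-[(4S,5Z,7R)-4,7-bis(methanesulfonyloxy)dec-5-en-1-yl]-6-methoxy-3,6-dihydro-1,2-dioxin-3-yl]acetate | CCC[C@@H](OS(C)(=O)=O)/C=C\[C@@H](OS(C)(=O)=O)CCC[C@@]1(OC)C=C[C@@H](CC(=O)OC)OO1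
F4 | step 12 | (3E)-hepta-1,3-diene | C=C/C=C/CCC
F5 | step 3 | (3S)-3-hydroxyoxolan-2-one | O=C1OCC[C@@H]1O
F6 | step 3 | (3S)-2-oxooxolan-3-yl trifluoromethanesulfonate | O=C1OCC[C@@H]1OS(=O)(=O)C(F)(F)F
F7 | step 3 | (3R)-3-[(2-methoxypropan-2-yl)peroxy]oxolan-2-one | O=C1OCC[C@H]1OOC(C)(C)OC
F8 | step 3 | (3R)-3-[(2-methoxypropan-2-yl)peroxy]oxolan-2-ol | OC1OCC[C@H]1OOC(C)(C)OC
F9 | step 3 | (7E,9R)-11-hydroxy-9-[(2-methoxypropan-2-yl)peroxy]undeca-1,7-dien-6-one | C=CCCCC(=O)/C=C/[C@@H](CCO)OOC(C)(C)OC
F10 | step 3 | (3R,4E)-3-[(2-methoxypropan-2-yl)peroxy]-6-oxoundeca-4,10-dienoic acid | C=CCCCC(=O)/C=C/[C@@H](CC(O)=O)OOC(C)(C)OC
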